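**Plan**

- Retrosynthesis: the ester C–O bond, the exocyclic C=CH2 and the two C–OH bonds of the ring cis-diol are cut first. The cyclopentane is then opened at the bond between the isopropyl carbinol carbon and its ring CH2 (samarium Barbier). Last come the bond from the ring-fusion CH to that acyl carbon and the bond from the quaternary methyl carbon to its CH2CH2 arm (three-component coupling on a cycloheptenone).
- Forward: the seven-membered ring is present from the start (cyclohepta-1,3-diene to enone 6). Cuprate addition and enolate alkylation put both arms on it, the five-membered ring is closed last (step 8), and the ring ketone is then turned into the methylidene/cis-diol array before esterification.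
- Enabling feature: in the cyclopentane the carbinol carbon (OH, isopropyl) is bonded to the ring-fusion CH, which sits next to the ester-bearing carbon of the seven-membered ring, and it is two CH2 groups away from the quaternary methyl carbon. An isobutyryl group on the fusion CH and a 2-bromoethyl arm on the quaternary carbon, trans to each other, therefore close by carbonyl addition without touching the trans ring fusion.
- Stereochemistry: one catalytic asymmetric step (step 2) sets the silyloxy carbon, the later ester carbon. It is relayed to the fusion CH (anti 1,4-addition), the quaternary carbon (alkylation anti to the new arm), the carbinol carbon (step 8) and the diol (osmylation anti to the angular methyl).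

Key step: step 8

Remark: 7 and 8 are taken as catalogue compounds. TBSO = tert-butyl(dimethyl)silyloxy. The azulene locants of the target name (3 carbinol C, 3a fusion CH, 4 ester C, 6 methylidene C, 7 and 8 diol C, 8a methyl C) are kept for all bicyclic compounds.

**Route**

Step 1
Reactants: 1 cyclohepta-1,3-diene
Product: 2 cis-6,7-dioxabicyclo[3.2.2]non-8-ene (meso endoperoxide)
Conditions: O2, tetraphenylporphyrin (cat.), hν, CH2Cl2, 0 °C
Reagents that add atoms: oxygen O=O
Why: Singlet oxygen should add to the cyclic 1,3-diene in a [4+2] cycloaddition, giving the meso endoperoxide with both C–O bonds on one face.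

Step 2
Reactants: 2 cis-6,7-dioxabicyclo[3.2.2]non-8-ene
Product: 3 (4S)-4-hydroxycyclohept-2-en-1-one
Conditions: cinchona-derived bifunctional amine (6'-OH, 9-O-acyl type, 10 mol %, the pseudo-enantiomer that gives the S alcohol), CH2Cl2, rt
Reagents that add atoms: none
Why: In this enantioselective Kornblum–DeLaMare rearrangement the chiral base should remove one of the two enantiotopic bridgehead hydrogens, so that this carbon becomes the ketone and the other keeps its oxygen as the (S)-carbinol.

Step 3
Reactants: 3 (4S)-4-hydroxycyclohept-2-en-1-one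
Product: 4 (4S)-4-TBSO-cyclohept-2-en-1-one
Conditions: TBSCl, imidazole, DMF, rt
Reagents that add atoms: tert-butyldimethylsilyl chloride CC(C)(C)[Si](C)(C)Cl
Why: Standard silylation of a secondary alcohol gives a group that survives organometallic steps and later directs the cuprate.

Step 4
Reactants: 4 (4S)-4-TBSO-cyclohept-2-en-1-one
Product: 5 (4S)-4-TBSO-2-iodocyclohept-2-en-1-one
Conditions: I2, pyridine, CH2Cl2, 0 °C to rt
Reagents that add atoms: iodine II
Why: α-Iodination of an enone by pyridine conjugate addition, iodination of the enolate and elimination should place iodine only on the α-carbon.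

Step 5
Reactants: 5 (4S)-4-TBSO-2-iodocyclohept-2-en-1-one
Product: 6 (4S)-4-TBSO-2-methylcyclohept-2-en-1-one
Conditions: Me4Sn, Pd2(dba)3 (cat.), AsPh3, CuI (cat.), NMP, 60 °C
Reagents that add atoms: tetramethylstannane C[Sn](C)(C)C
Why: Stille coupling of an α-iodoenone with tetramethyltin should replace iodine by the methyl group that becomes the angular methyl.

Step 6
Reactants: 6 (4S)-4-TBSO-2-methylcyclohept-2-en-1-one; 7 2-bromo-3-methylbut-1-ene; 8 2-bromoethyl trifluoromethanesulfonate
Product: 10 (2S,3S,4S)-2-(2-bromoethyl)-4-TBSO-2-methyl-3-(3-methylbut-1-en-2-yl)cycloheptan-1-one, via lithium enolate 9 (not isolated)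
Conditions: 7 (2.2 equiv), t-BuLi (4.4 equiv), Et2O, −78 °C; CuI (1.1 equiv), −78 to −40 °C; 6, −78 °C; then HMPA, 8, −78 to −20 °C
Reagents that add atoms: none
Why: In this three-component coupling (cuprate 1,4-addition, then enolate alkylation, as in prostaglandin syntheses) the alkenyl group should add trans to the γ-silyloxy group, and the enolate should then be alkylated by the triflate end of 8 at the methyl-bearing carbon, trans to the new alkenyl group.

Step 7
Reactants: 10 (2S,3S,4S)-2-(2-bromoethyl)-4-TBSO-2-methyl-3-(3-methylbut-1-en-2-yl)cycloheptan-1-one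
Product: 12 (2S,3S,4S)-2-(2-bromoethyl)-4-TBSO-2-methyl-3-(2-methylpropanoyl)cycloheptan-1-one, via ozonide 11 (not isolated)
Conditions: O3, CH2Cl2, −78 °C; then Me2S, −78 °C to rt
Reagents that add atoms: ozone [O-][O+]=O
Why: Ozonolysis of the only C=C (1,1-disubstituted) with reductive work-up should unmask the isobutyryl ketone under neutral conditions that leave the α-stereocentre and the β-silyloxy group alone.

Step 8
Reactants: 12 (2S,3S,4S)-2-(2-bromoethyl)-4-TBSO-2-methyl-3-(2-methylpropanoyl)cycloheptan-1-one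
Product: 14 (3R,3aS,4S,8aS)-4-TBSO-3-hydroxy-8a-methyl-3-(propan-2-yl)decahydroazulen-8-one (trans-fused), via alkylsamarium 13 (not isolated)
Conditions: SmI2 (2.4 equiv), NiI2 (2 mol %), THF, 0 °C; then aq. NH4Cl
Reagents that add atoms: none
Why: SmI2 should reduce the primary C–Br bond in two one-electron steps to the alkylsamarium(III) 13, which adds to the isobutyryl carbonyl; the closest known reaction is the intramolecular samarium Barbier cyclisation of ω-halo ketones. The cyclopentane closes in the 5-exo-trig mode by joining the CH2 end of the bromoethyl arm to the acyl carbon, so both ring-fusion carbons stay sp3 and their trans relation from step 6 is carried into a trans-fused hydroazulene. The only new stereocentre is the carbinol carbon: in the transition state the carbonyl plane lies across the forming ring, with one carbonyl substituent next to the ring-fusion hydrogen and the other next to the silyloxy-bearing ring carbon. The isopropyl group should take the side of the hydrogen, which puts the oxygen on the face of the angular methyl. The step needs reduction of C–Br in preference to ketyl formation at either ketone, and attack on the side-chain ketone and not the ring ketone. Halide reduction is faster than dialkyl ketone reduction under nickel catalysis, and attack on the ring ketone would require a four-membered ring.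

Step 9
Reactants: 14 (3R,3aS,4S,8aS)-4-TBSO-3-hydroxy-8a-methyl-3-(propan-2-yl)decahydroazulen-8-one
Product: 16 (3R,3aS,4S,8aS)-4-TBSO-3-hydroxy-8a-methyl-3-(propan-2-yl)-1,2,3,3a,4,5,6,8a-octahydroazulen-8-yl trifluoromethanesulfonate, via dipotassium enolate 15 (not isolated)
Conditions: KHMDS (2.2 equiv), THF, −78 °C; PhNTf2, −78 to 0 °C; aq. NH4Cl
Reagents that add atoms: N-phenylbis(trifluoromethanesulfonimide) O=S(=O)(N(c1ccccc1)S(=O)(=O)C(F)(F)F)C(F)(F)F
Why: The ketone can enolise only towards its CH2 side because the other α-carbon is quaternary, and O-sulfonylation of that enolate should give the enol triflate while the hindered tertiary alkoxide is returned as the alcohol.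

Step 10
Reactants: 16 (3R,3aS,4S,8aS)-4-TBSO-3-hydroxy-8a-methyl-3-(propan-2-yl)-1,2,3,3a,4,5,6,8a-octahydroazulen-8-yl trifluoromethanesulfonate
Product: 17 (3R,3aS,4S,8aR)-4-TBSO-8a-methyl-3-(propan-2-yl)-1,2,3,3a,4,5,6,8a-octahydroazulen-3-ol
Conditions: Pd(OAc)2 (cat.), PPh3, Bu3N, HCO2H, DMF, 60 °C
Reagents that add atoms: none
Why: Palladium-catalysed formate reduction of the enol triflate (oxidative addition, formate exchange, loss of CO2, reductive elimination) should replace OTf by H and leave a cis C=C next to the quaternary carbon.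

Step 11
Reactants: 17 (3R,3aS,4S,8aR)-4-TBSO-8a-methyl-3-(propan-2-yl)-1,2,3,3a,4,5,6,8a-octahydroazulen-3-ol
Product: 18 (3R,3aS,4S,8aR)-4-TBSO-3-hydroxy-8a-methyl-3-(propan-2-yl)-2,3,3a,4,5,8a-hexahydroazulen-6(1H)-one
Conditions: Rh2(cap)4 (cat.), t-BuOOH, K2CO3, CH2Cl2, rt
Reagents that add atoms: tert-butyl hydroperoxide CC(C)(C)OO
Why: In this allylic C–H oxidation the cycloheptene has a single allylic CH2 (the other allylic position is the quaternary carbon), and the allyl radical should be oxygenated at its unhindered terminus to give the enone with the C=C where it was.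

Step 12
Reactants: 18 (3R,3aS,4S,8aR)-4-TBSO-3-hydroxy-8a-methyl-3-(propan-2-yl)-2,3,3a,4,5,8a-hexahydroazulen-6(1H)-one
Product: 19 (3R,3aS,4S,7S,8S,8aS)-4-TBSO-3,7,8-trihydroxy-8a-methyl-3-(propan-2-yl)octahydroazulen-6(1H)-one
Conditions: OsO4 (cat.), NMO, citric acid, acetone/t-BuOH/H2O, rt
Reagents that add atoms: N-methylmorpholine N-oxide C[N+]1([O-])CCOCC1; water O
Why: Catalytic osmium dihydroxylation should add both hydroxyls syn to the enone C=C from the face opposite the axial angular methyl on the adjacent quaternary carbon, giving the cis-diol trans to that methyl.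

Step 13
Reactants: 19 (3R,3aS,4S,7S,8S,8aS)-4-TBSO-3,7,8-trihydroxy-8a-methyl-3-(propan-2-yl)octahydroazulen-6(1H)-one
Product: 20 7,8-O-isopropylidene derivative of 19 (cis-fused dioxolane)
Conditions: 2,2-dimethoxypropane, PPTS (cat.), CH2Cl2, rt
Reagents that add atoms: 2,2-dimethoxypropane COC(C)(C)OC
Why: Acid-catalysed transketalisation should tie up only the cis-1,2-diol, which blocks retro-aldol cleavage of the β-hydroxy ketone in the next, basic step.

Step 14
Reactants: 20 7,8-O-isopropylidene derivative of 19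
Product: 21 (3R,3aS,4S,7R,8S,8aS)-4-TBSO-7,8-(isopropylidenedioxy)-8a-methyl-6-methylidene-3-(propan-2-yl)decahydroazulen-3-ol
Conditions: Ph3PCH3Br, KHMDS (excess ylide), THF, 0 °C to rt
Reagents that add atoms: methyltriphenylphosphonium bromide C[P+](c1ccccc1)(c1ccccc1)c1ccccc1.[Br-]
Why: Wittig methylenation of the ring ketone should install the exocyclic methylidene, with the tertiary alcohol merely deprotonated and recovered on work-up.

Step 15
Reactants: 21 (3R,3aS,4S,7R,8S,8aS)-4-TBSO-7,8-(isopropylidenedioxy)-8a-methyl-6-methylidene-3-(propan-2-yl)decahydroazulen-3-ol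
Product: 22 (3R,3aS,4S,7R,8S,8aS)-7,8-(isopropylidenedioxy)-8a-methyl-6-methylidene-3-(propan-2-yl)decahydroazulene-3,4-diol
Conditions: TBAF, THF, rt to 40 °C
Reagents that add atoms: none
Why: Fluoride cleavage of the silyl ether should free the secondary alcohol without affecting the acetonide or the alkene.

Step 16
Reactants: 22 (3R,3aS,4S,7R,8S,8aS)-7,8-(isopropylidenedioxy)-8a-methyl-6-methylidene-3-(propan-2-yl)decahydroazulene-3,4-diol; 23 3-methylbutanoic anhydride
Product: 24 (3R,3aS,4S,7R,8S,8aS)-3-hydroxy-7,8-(isopropylidenedioxy)-8a-methyl-6-methylidene-3-(propan-2-yl)decahydroazulen-4-yl 3-methylbutanoate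
Conditions: 23, DMAP, Et3N, CH2Cl2, rt
Reagents that add atoms: none
Why: DMAP-catalysed acylation should esterify the only secondary alcohol, since the tertiary carbinol is too hindered to react.

Step 17
Reactants: 24 (3R,3aS,4S,7R,8S,8aS)-3-hydroxy-7,8-(isopropylidenedioxy)-8a-methyl-6-methylidene-3-(propan-2-yl)decahydroazulen-4-yl 3-methylbutanoate
Product: 25 (3R,3aS,4S,7R,8S,8aS)-3,7,8-trihydroxy-8a-methyl-6-methylidene-3-(propan-2-yl)decahydroazulen-4-yl 3-methylbutanoate
Conditions: AcOH/H2O 4:1, 40 °C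
Reagents that add atoms: none
Why: Mild aqueous acid should hydrolyse the acetonide while the ester, the tertiary alcohol and the allylic diol remain intact.

**Compound list**

1 | cyclohepta-1,3-diene | C1=CC=CCCC1 | starting material
2 | cis-6,7-dioxabicyclo[3.2.2]non-8-ene (meso) | C1C[C@H]2C=C[C@@H](C1)OO2 | intermediate
3 | (4S)-4-hydroxycyclohept-2-en-1-one | C1C[C@H](O)C=CC(=O)C1 | intermediate
4 | (4S)-4-TBSO-cyclohept-2-en-1-one | C1C[C@H](O[Si](C)(C)C(C)(C)C)C=CC(=O)C1 | intermediate
5 | (4S)-4-TBSO-2-iodocyclohept-2-en-1-one | C1C[C@H](O[Si](C)(C)C(C)(C)C)C=C(I)C(=O)C1 | intermediate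
6 | (4S)-4-TBSO-2-methylcyclohept-2-en-1-one | C1C[C@H](O[Si](C)(C)C(C)(C)C)C=C(C)C(=O)C1 | intermediate
7 | 2-bromo-3-methylbut-1-ene | C=C(Br)C(C)C | starting material
8 | 2-bromoethyl trifluoromethanesulfonate | BrCCOS(=O)(=O)C(F)(F)F | starting material
9 | lithium (3S,4S)-4-TBSO-2-methyl-3-(3-methylbut-1-en-2-yl)cyclohept-1-en-1-olate | C1C[C@H](O[Si](C)(C)C(C)(C)C)[C@@H](C(=C)C(C)C)C(C)=C([O-])C1.[Li+] | intermediate
10 | (2S,3S,4S)-2-(2-bromoethyl)-4-TBSO-2-methyl-3-(3-methylbut-1-en-2-yl)cycloheptan-1-one | C1C[C@H](O[Si](C)(C)C(C)(C)C)[C@@H](C(=C)C(C)C)[C@](C)(CCBr)C(=O)C1 | intermediate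
11 | ozonide of 10 (1,2,4-trioxolane at the former C=CH2, mixture at the trioxolane carbon) | C1C[C@H](O[Si](C)(C)C(C)(C)C)[C@@H](C2(C(C)C)OCOO2)[C@](C)(CCBr)C(=O)C1 | intermediate
12 | (2S,3S,4S)-2-(2-bromoethyl)-4-TBSO-2-methyl-3-(2-methylpropanoyl)cycloheptan-1-one | C1C[C@H](O[Si](C)(C)C(C)(C)C)[C@@H](C(=O)C(C)C)[C@](C)(CCBr)C(=O)C1 | intermediate
13 | alkylsamarium(III) diiodide from 12 (Sm in place of Br) | C1C[C@H](O[Si](C)(C)C(C)(C)C)[C@@H](C(=O)C(C)C)[C@](C)(CC[Sm](I)I)C(=O)C1 | intermediate
14 | (3R,3aS,4S,8aS)-4-TBSO-3-hydroxy-8a-methyl-3-(propan-2-yl)decahydroazulen-8-one, trans-fused | C1C[C@H](O[Si](C)(C)C(C)(C)C)[C@@H]2[C@](C)(CC[C@@]2(O)C(C)C)C(=O)C1 | intermediate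
15 | dipotassium alkoxide enolate of 14 | C1C[C@H](O[Si](C)(C)C(C)(C)C)[C@@H]2[C@](C)(CC[C@@]2([O-])C(C)C)C([O-])=C1.[K+].[K+] | intermediate
16 | (3R,3aS,4S,8aS)-4-TBSO-3-hydroxy-8a-methyl-3-(propan-2-yl)-1,2,3,3a,4,5,6,8a-octahydroazulen-8-yl trifluoromethanesulfonate | C1C[C@H](O[Si](C)(C)C(C)(C)C)[C@@H]2[C@](C)(CC[C@@]2(O)C(C)C)C(OS(=O)(=O)C(F)(F)F)=C1 | intermediate
17 | (3R,3aS,4S,8aR)-4-TBSO-8a-methyl-3-(propan-2-yl)-1,2,3,3a,4,5,6,8a-octahydroazulen-3-ol | C1C[C@H](O[Si](C)(C)C(C)(C)C)[C@@H]2[C@](C)(CC[C@@]2(O)C(C)C)C=C1 | intermediate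
18 | (3R,3aS,4S,8aR)-4-TBSO-3-hydroxy-8a-methyl-3-(propan-2-yl)-2,3,3a,4,5,8a-hexahydroazulen-6(1H)-one | O=C1C[C@H](O[Si](C)(C)C(C)(C)C)[C@@H]2[C@](C)(CC[C@@]2(O)C(C)C)C=C1 | intermediate
19 | (3R,3aS,4S,7S,8S,8aS)-4-TBSO-3,7,8-trihydroxy-8a-methyl-3-(propan-2-yl)octahydroazulen-6(1H)-one | O=C1C[C@H](O[Si](C)(C)C(C)(C)C)[C@@H]2[C@](C)(CC[C@@]2(O)C(C)C)[C@H](O)[C@@H]1O | intermediate
20 | 7,8-O-isopropylidene derivative of 19 | O=C1C[C@H](O[Si](C)(C)C(C)(C)C)[C@@H]2[C@](C)(CC[C@@]2(O)C(C)C)[C@H](OC(C)(C)O3)[C@@H]13 | intermediate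
21 | (3R,3aS,4S,7R,8S,8aS)-4-TBSO-7,8-(isopropylidenedioxy)-8a-methyl-6-methylidene-3-(propan-2-yl)decahydroazulen-3-ol | C=C1C[C@H](O[Si](C)(C)C(C)(C)C)[C@@H]2[C@](C)(CC[C@@]2(O)C(C)C)[C@H](OC(C)(C)O3)[C@@H]13 | intermediate
22 | (3R,3aS,4S,7R,8S,8aS)-7,8-(isopropylidenedioxy)-8a-methyl-6-methylidene-3-(propan-2-yl)decahydroazulene-3,4-diol | C=C1C[C@H](O)[C@@H]2[C@](C)(CC[C@@]2(O)C(C)C)[C@H](OC(C)(C)O3)[C@@H]13 | intermediate
23 | 3-methylbutanoic anhydride | CC(C)CC(=O)OC(=O)CC(C)C | starting material
24 | (3R,3aS,4S,7R,8S,8aS)-3-hydroxy-7,8-(isopropylidenedioxy)-8a-methyl-6-methylidene-3-(propan-2-yl)decahydroazulen-4-yl 3-methylbutanoate | C=C1C[C@H](OC(=O)CC(C)C)[C@@H]2[C@](C)(CC[C@@]2(O)C(C)C)[C@H](OC(C)(C)O3)[C@@H]13 | intermediate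
25 | (3R,3aS,4S,7R,8S,8aS)-3,7,8-trihydroxy-8a-methyl-6-methylidene-3-(propan-2-yl)decahydroazulen-4-yl 3-methylbutanoate | C=C1C[C@H](OC(=O)CC(C)C)[C@@H]2[C@](C)(CC[C@@]2(O)C(C)C)[C@H](O)[C@@H]1O | target

**Totals and risks**

Total step count: 17. Longest linear sequence: 17 steps (fully linear from 1).

Steps most likely to fail:

Step 6. The hard triflate may alkylate the fully substituted enolate on oxygen, the enolate may simply be protonated or may eliminate HOTf from the reagent, and the branched alkenyl cuprate may add slowly to the α-substituted enone. The fallback sets out from 6 and uses the same cuprate addition, but traps the enolate with allyl iodide, a soft electrophile that alkylates on carbon, to give the allyl ketone F1. Ozonolysis of both terminal alkenes (O3, then Me2S) should give the keto aldehyde F2. NaBH(OAc)3 should reduce only the aldehyde to the primary alcohol F3, and PPh3/I2/imidazole should convert it into the iodide F4. F4 is closed with SmI2 as in step 8 and comes back to the route at 14.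

Step 8. Electron transfer may go to the ketones (ketyl formation, pinacol coupling or plain reduction), the organosamarium may be protonated before it adds, and attack on the hindered isopropyl ketone may be slow or take the wrong face. The fallback closes the ring on an aldehyde and brings in the isopropyl group last. It sets out from 6: lithium divinylcuprate addition and alkylation with 8 should give the vinyl ketone F5. The ring ketone is converted into its enol triflate F6 (KHMDS, Comins' reagent, −78 °C), and ozonolysis of the vinyl group, which the electron-poor enol triflate should survive, gives the aldehyde F7. SmI2 closure on the aldehyde should give the cyclopentanol F8 as a mixture of carbinol epimers, which does not matter because Dess–Martin oxidation gives the trans-fused cyclopentanone F9. Isopropylmagnesium chloride with CeCl3 at −78 °C should add to F9 from the face of the ring-fusion hydrogen, away from the silyloxy-bearing carbon, and comes back to the route at 16.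

Step 11. The delocalised allyl radical may be oxygenated at the terminus next to the quaternary carbon, which would give the transposed enone, or the oxidation may stop at the allylic peroxide or alcohol. The fallback is a Wharton transposition that sets out from 14. IBX in DMSO at 70 °C should dehydrogenate the ketone to the enone F10. Alkaline hydrogen peroxide should epoxidise it from the face opposite the angular methyl to give the epoxy ketone F11. Hydrazine hydrate with acetic acid should give the transposed allylic alcohol F12, and Dess–Martin oxidation of F12 comes back to the route at 18.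

Further compounds

F1 | step 6 | (2S,3S,4S)-4-TBSO-2-methyl-3-(3-methylbut-1-en-2-yl)-2-(prop-2-en-1-yl)cycloheptan-1-one | C1C[C@H](O[Si](C)(C)C(C)(C)C)[C@@H](C(=C)C(C)C)[C@](C)(CC=C)C(=O)C1
F2 | step 6 | 2-[(1S,2S,3S)-3-TBSO-1-methyl-2-(2-methylpropanoyl)-7-oxocycloheptyl]acetaldehyde | C1C[C@H](O[Si](C)(C)C(C)(C)C)[C@@H](C(=O)C(C)C)[C@](C)(CC=O)C(=O)C1
F3 | step 6 | (2S,3S,4S)-4-TBSO-2-(2-hydroxyethyl)-2-methyl-3-(2-methylpropanoyl)cycloheptan-1-one | C1C[C@H](O[Si](C)(C)C(C)(C)C)[C@@H](C(=O)C(C)C)[C@](C)(CCO)C(=O)C1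
F4 | step 6 | (2S,3S,4S)-4-TBSO-2-(2-iodoethyl)-2-methyl-3-(2-methylpropanoyl)cycloheptan-1-one | C1C[C@H](O[Si](C)(C)C(C)(C)C)[C@@H](C(=O)C(C)C)[C@](C)(CCI)C(=O)C1
F5 | step 8 | (2S,3S,4S)-2-(2-bromoethyl)-4-TBSO-3-ethenyl-2-methylcycloheptan-1-one | C1C[C@H](O[Si](C)(C)C(C)(C)C)[C@@H](C=C)[C@](C)(CCBr)C(=O)C1
F6 | step 8 | (5S,6S,7S)-7-(2-bromoethyl)-5-TBSO-6-ethenyl-7-methylcyclohept-1-en-1-yl trifluoromethanesulfonate | C1C[C@H](O[Si](C)(C)C(C)(C)C)[C@@H](C=C)[C@](C)(CCBr)C(OS(=O)(=O)C(F)(F)F)=C1
F7 | step 8 | (5S,6S,7S)-7-(2-bromoethyl)-5-TBSO-6-formyl-7-methylcyclohept-1-en-1-yl trifluoromethanesulfonate | C1C[C@H](O[Si](C)(C)C(C)(C)C)[C@@H](C=O)[C@](C)(CCBr)C(OS(=O)(=O)C(F)(F)F)=C1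
F8 | step 8 | trans-fused cyclopentanol from F7 (3-hydroxy epimers; other centres as in F9) | C1C[C@H](O[Si](C)(C)C(C)(C)C)[C@@H]2[C@](C)(CCC2O)C(OS(=O)(=O)C(F)(F)F)=C1
F9 | step 8 | (3aS,4S,8aS)-4-TBSO-8a-methyl-3-oxo-1,2,3,3a,4,5,6,8a-octahydroazulen-8-yl trifluoromethanesulfonate | C1C[C@H](O[Si](C)(C)C(C)(C)C)[C@@H]2[C@](C)(CC[C@@]2(O)C(C)C)C(OS(=O)(=O)C(F)(F)F)=C1
F10 | step 11 | (3R,3aS,4S,8aS)-4-TBSO-3-hydroxy-8a-methyl-3-(propan-2-yl)-2,3,3a,4,5,8a-hexahydroazulen-8(1H)-one | C1C[C@H](O[Si](C)(C)C(C)(C)C)[C@@H]2[C@](C)(CC[C@@]2(O)C(C)C)C(=O)C=1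
F11 | step 11 | 6,7-epoxide of F10 with the oxygen on the face opposite the 8a-methyl | O1[C@@H]2C[C@H](O[Si](C)(C)C(C)(C)C)[C@@H]3[C@](C)(CC[C@@]3(O)C(C)C)C(=O)[C@H]12
F12 | step 11 | 4-TBSO-8a-methyl-3-(propan-2-yl)-1,2,3,3a,4,5,6,8a-octahydroazulene-3,6-diol (6-OH on the face opposite the 8a-methyl) | O[C@@H]1C[C@H](O[Si](C)(C)C(C)(C)C)[C@@H]2[C@](C)(CC[C@@]2(O)C(C)C)C=C1
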